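**Retrosynthetic overview**

1. Kazinol B ⇐ one reagent-free thermal isomerisation of a (2S)-flavan carrying a 3'-O-(1,1-dimethylallyl) and a 4'-O-(1,1-dimethylpropargyl) ether (Claisen → 2'-prenyl/3'-OH; propargyl-Claisen cascade → chromene ring, formed last).
2. Flavan C-ring ⇐ ring expansion: the aryl radical of an o-iodoaryl (S)-1-arylallyl ether closes 5-exo to a dihydrobenzofuranylmethyl radical, which undergoes a 1,2-aryl (neophyl) shift to the chroman (C4–C4a bond; C2 untouched).
3. O1–C2 bond and the only stereocentre ⇐ Ir-catalysed asymmetric allylic etherification of a B-ring cinnamyl carbonate with an A-ring 2-iodophenoxide.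
4. Building blocks: catechol (1), 3-chloro-3-methylbut-1-yne (2, used twice) and prop-2-yn-1-ol (3) give the cinnamyl carbonate; resorcinol (4) gives the iodophenol.
5. Ring order: A and B benzene rings are bought; transient dihydrobenzofuran → chroman C-ring by ring expansion; 2,2-dimethylchromene ring last.

Assumption: the ligand enantiomer written in step 10 is the one expected by analogy with cinnamyl carbonates to give the (S)-ether; the sense is checked on the first run and the mirror-image ligand is used if it is opposite.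

**Route**

Step 1
Reactants: 1 catechol; 2 3-chloro-3-methylbut-1-yne
Product: 5 2-[(2-methylbut-3-yn-2-yl)oxy]phenol
Conditions: 1 (3 eq), DBU (1.1 eq), CuCl2·2H2O (1 mol %), MeCN, 0 °C
Reagents that add atoms: none
Why: Cu-catalysed O-propargylation of a phenol with a tertiary propargylic chloride (copper-allenylidene/SN1 type); excess catechol keeps it at the mono-ether, and this arm later becomes the C-prenyl group.

Step 2
Reactants: 5 2-[(2-methylbut-3-yn-2-yl)oxy]phenol
Product: 6 4-bromo-2-[(2-methylbut-3-yn-2-yl)oxy]phenol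
Conditions: NBS (1.0 eq), MeCN, −20 → 0 °C
Reagents that add atoms: N-bromosuccinimide, O=C1CCC(=O)N1Br
Why: electrophilic aromatic bromination goes para to the free OH (a stronger director than the twisted tert-alkyl ether), which places the future C1' para to the oxygen that becomes the chromene oxygen; the terminal alkyne is inert to NBS without silver or base.

Step 3
Reactants: 6 4-bromo-2-[(2-methylbut-3-yn-2-yl)oxy]phenol
Product: 7 4-bromo-2-[(2-methylbut-3-en-2-yl)oxy]phenol
Conditions: H2 (1 atm, 1.0 eq uptake), Lindlar catalyst, quinoline, EtOAc, rt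
Reagents that add atoms: none
Why: Lindlar semihydrogenation stops at the alkene and does not hydrogenolyse the aryl bromide, giving the 1,1-dimethylallyl ether needed for the final Claisen.

Step 4
Reactants: 3 prop-2-yn-1-ol
Product: 9 (E)-3-(4,4,5,5-tetramethyl-1,3,2-dioxaborolan-2-yl)prop-2-en-1-ol, via O-borylated alkenylboronate 8 (not isolated)
Conditions: HBpin (2.2 eq), Cp2Zr(H)Cl (5 mol %), Et3N (10 mol %), neat, 60 °C; aq. NH4Cl work-up
Reagents that add atoms: pinacolborane, [H]B1OC(C)(C)C(C)(C)O1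
Why: the first equivalent of borane caps the OH (H2 loss) and the second adds syn across the terminal alkyne (Zr-catalysed hydroboration) to give the (E)-alkenylboronate; the O–B bond is hydrolysed on work-up.

Step 5
Reactants: 7 4-bromo-2-[(2-methylbut-3-en-2-yl)oxy]phenol; 9 (E)-3-(4,4,5,5-tetramethyl-1,3,2-dioxaborolan-2-yl)prop-2-en-1-ol
Product: 10 4-[(E)-3-hydroxyprop-1-en-1-yl]-2-[(2-methylbut-3-en-2-yl)oxy]phenol
Conditions: XPhos Pd G3 (2 mol %), K3PO4 (3 eq), THF/H2O 4:1, 45 °C
Reagents that add atoms: none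
Why: Suzuki–Miyaura coupling with retention of the (E)-geometry; the active catalyst allows 45 °C, well below the temperature at which the 1,1-dimethylallyl ether rearranges.

Step 6
Reactants: 10 4-[(E)-3-hydroxyprop-1-en-1-yl]-2-[(2-methylbut-3-en-2-yl)oxy]phenol; 2 3-chloro-3-methylbut-1-yne
Product: 11 (E)-3-{3-[(2-methylbut-3-en-2-yl)oxy]-4-[(2-methylbut-3-yn-2-yl)oxy]phenyl}prop-2-en-1-ol
Conditions: 2 (1.5 eq), DBU (1.6 eq), CuCl2·2H2O (1 mol %), MeCN, 0 °C
Reagents that add atoms: none
Why: the same Cu-catalysed propargylation is selective for the phenoxide over the primary allylic alcohol and installs the arm that later becomes the chromene ring.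

Step 7
Reactants: 11 (E)-3-{3-[(2-methylbut-3-en-2-yl)oxy]-4-[(2-methylbut-3-yn-2-yl)oxy]phenyl}prop-2-en-1-ol
Product: 12 methyl (E)-3-{3-[(2-methylbut-3-en-2-yl)oxy]-4-[(2-methylbut-3-yn-2-yl)oxy]phenyl}prop-2-en-1-yl carbonate
Conditions: ClCO2Me (1.3 eq), pyridine, CH2Cl2, 0 °C
Reagents that add atoms: methyl chloroformate, COC(=O)Cl
Why: O-acylation gives the linear allylic methyl carbonate, the standard electrophile for Ir-catalysed allylic substitution.

Step 8
Reactants: 4 resorcinol
Product: 13 4-iodobenzene-1,3-diol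
Conditions: ICl (1.0 eq), Et2O, 0 °C → rt
Reagents that add atoms: iodine monochloride, ClI
Why: electrophilic aromatic iodination at C4 (para to one OH, ortho to the other) gives the iodide that becomes C4a, para to the future 7-OH.

Step 9
Reactants: 13 4-iodobenzene-1,3-diol
Product: 14 2-iodo-5-[(triisopropylsilyl)oxy]phenol
Conditions: TIPSCl (1.05 eq), imidazole (2 eq), CH2Cl2, −20 → 0 °C
Reagents that add atoms: chlorotri(propan-2-yl)silane, CC(C)[Si](Cl)(C(C)C)C(C)C
Why: sterically controlled silylation takes the unhindered OH para to iodine, leaving the ortho-iodo OH as the only nucleophile for the next step.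

Step 10
Reactants: 12 methyl (E)-3-{3-[(2-methylbut-3-en-2-yl)oxy]-4-[(2-methylbut-3-yn-2-yl)oxy]phenyl}prop-2-en-1-yl carbonate; 14 2-iodo-5-[(triisopropylsilyl)oxy]phenol
Product: 16 4-iodo-3-{[(1S)-1-{3-[(2-methylbut-3-en-2-yl)oxy]-4-[(2-methylbut-3-yn-2-yl)oxy]phenyl}prop-2-en-1-yl]oxy}phenol, via silyl ether 15 (not isolated)
Conditions: 14, LiHMDS (1.0 eq), THF, 0 °C; 12 (1.1 eq), [Ir(cod)Cl]2 (2 mol %), (Sa,Sc,Sc)-BINOL bis(1-phenylethyl)amine phosphoramidite (4 mol %, n-PrNH2-activated), THF, 30 °C; then TBAF (1.2 eq), 0 °C; Et3N-buffered silica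
Reagents that add atoms: none
Why: Ir-catalysed asymmetric allylic etherification in which the lithium aryloxide attacks the aryl-substituted terminus of the (π-allyl)Ir complex, the phosphoramidite fixing the face to give the branched (S)-ether (this sets C2); fluoride then removes the TIPS group in the same flask.

Step 11
Reactants: 16 4-iodo-3-{[(1S)-1-{3-[(2-methylbut-3-en-2-yl)oxy]-4-[(2-methylbut-3-yn-2-yl)oxy]phenyl}prop-2-en-1-yl]oxy}phenol
Product: 19 (2S)-2-{3-[(2-methylbut-3-en-2-yl)oxy]-4-[(2-methylbut-3-yn-2-yl)oxy]phenyl}-3,4-dihydro-2H-chromen-7-ol, via dihydrobenzofuranylmethyl radical 17 (not isolated), via chroman-3-yl radical 18 (not isolated)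
Conditions: Bu3SnH (1.2 eq) + V-65 (0.3 eq) by syringe pump over 12 h, PhH (2 mM), 65 °C
Reagents that add atoms: none
Why: Proposed new method: hydride-starved reductive radical ring expansion. Bu3Sn• abstracts iodine and the aryl radical closes 5-exo-trig on the internal vinyl carbon (k > 10^9 s⁻¹) to the primary radical 17. Because Bu3SnH is held near 10⁻⁴ M (estimated k_H[SnH] ≈ 10²–10³ s⁻¹), 17 should live long enough for the neophyl 1,2-aryl shift: 3-exo attack on the ring-fusion ipso carbon, then cleavage of the old C3–aryl bond (estimated k ≈ 10⁴ s⁻¹ at 65 °C from the parent neophyl radical). This expands the dihydrobenzofuran to the secondary chroman-3-yl radical 18, which is then reduced. The minor direct 6-endo closure gives the same 18, and C2 never carries spin, so the (S) centre is retained. Closest known reaction type: stannane-mediated aryl-radical cyclisation of o-haloaryl allyl ethers and the neophyl rearrangement of the resulting (dihydrobenzofuran-3-yl)methyl radicals, not yet used on enantioenriched 1-arylallyl aryl ethers as a flavan synthesis.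

Step 12
Reactants: 19 (2S)-2-{3-[(2-methylbut-3-en-2-yl)oxy]-4-[(2-methylbut-3-yn-2-yl)oxy]phenyl}-3,4-dihydro-2H-chromen-7-ol
Product: 20 kazinol B, (2S)-2-[8-hydroxy-2,2-dimethyl-7-(3-methylbut-2-en-1-yl)-2H-chromen-6-yl]-3,4-dihydro-2H-chromen-7-ol
Conditions: o-xylene (0.05 M), degassed, 140 °C, 6 h
Reagents that add atoms: none
Why: two thermal sigmatropic sequences run in one pot: aromatic Claisen rearrangement of the 1,1-dimethylallyl ether delivers the prenyl group to the only free ortho carbon (C2') and frees 3'-OH, and the propargyl Claisen/[1,5]-H shift/oxa-6π sequence closes the 2,2-dimethylchromene at C5'; neutral conditions leave C2 untouched.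

**Compound list**

1 | catechol | Oc1ccccc1O | starting material
2 | 3-chloro-3-methylbut-1-yne | CC(C)(Cl)C#C | starting material
3 | prop-2-yn-1-ol | OCC#C | starting material
4 | resorcinol | Oc1cccc(O)c1 | starting material
5 | 2-[(2-methylbut-3-yn-2-yl)oxy]phenol | C#CC(C)(C)Oc1ccccc1O | intermediate
6 | 4-bromo-2-[(2-methylbut-3-yn-2-yl)oxy]phenol | C#CC(C)(C)Oc1cc(Br)ccc1O | intermediate
7 | 4-bromo-2-[(2-methylbut-3-en-2-yl)oxy]phenol | C=CC(C)(C)Oc1cc(Br)ccc1O | intermediate
8 | 2-[(E)-3-[(4,4,5,5-tetramethyl-1,3,2-dioxaborolan-2-yl)oxy]prop-1-en-1-yl]-4,4,5,5-tetramethyl-1,3,2-dioxaborolane | CC1(C)OB(OC/C=C/B2OC(C)(C)C(C)(C)O2)OC1(C)C | intermediate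
9 | (E)-3-(4,4,5,5-tetramethyl-1,3,2-dioxaborolan-2-yl)prop-2-en-1-ol | OC/C=C/B1OC(C)(C)C(C)(C)O1 | intermediate
10 | 4-[(E)-3-hydroxyprop-1-en-1-yl]-2-[(2-methylbut-3-en-2-yl)oxy]phenol | C=CC(C)(C)Oc1cc(/C=C/CO)ccc1O | intermediate
11 | (E)-3-{3-[(2-methylbut-3-en-2-yl)oxy]-4-[(2-methylbut-3-yn-2-yl)oxy]phenyl}prop-2-en-1-ol | C=CC(C)(C)Oc1cc(/C=C/CO)ccc1OC(C)(C)C#C | intermediate
12 | methyl (E)-3-{3-[(2-methylbut-3-en-2-yl)oxy]-4-[(2-methylbut-3-yn-2-yl)oxy]phenyl}prop-2-en-1-yl carbonate | C=CC(C)(C)Oc1cc(/C=C/COC(=O)OC)ccc1OC(C)(C)C#C | intermediate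
13 | 4-iodobenzene-1,3-diol | Oc1ccc(I)c(O)c1 | intermediate
14 | 2-iodo-5-[(triisopropylsilyl)oxy]phenol | CC(C)[Si](Oc1ccc(I)c(O)c1)(C(C)C)C(C)C | intermediate
15 | {4-iodo-3-{[(1S)-1-{3-[(2-methylbut-3-en-2-yl)oxy]-4-[(2-methylbut-3-yn-2-yl)oxy]phenyl}prop-2-en-1-yl]oxy}phenoxy}triisopropylsilane | C=C[C@H](Oc1cc(O[Si](C(C)C)(C(C)C)C(C)C)ccc1I)c1ccc(OC(C)(C)C#C)c(OC(C)(C)C=C)c1 | intermediate
16 | 4-iodo-3-{[(1S)-1-{3-[(2-methylbut-3-en-2-yl)oxy]-4-[(2-methylbut-3-yn-2-yl)oxy]phenyl}prop-2-en-1-yl]oxy}phenol | C=C[C@H](Oc1cc(O)ccc1I)c1ccc(OC(C)(C)C#C)c(OC(C)(C)C=C)c1 | intermediate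
17 | [(2S)-6-hydroxy-2-{3-[(2-methylbut-3-en-2-yl)oxy]-4-[(2-methylbut-3-yn-2-yl)oxy]phenyl}-2,3-dihydro-1-benzofuran-3-yl]methyl radical (C3 epimers) | [CH2]C1[C@H](Oc2cc(O)ccc12)c1ccc(OC(C)(C)C#C)c(OC(C)(C)C=C)c1 | intermediate
18 | (2S)-7-hydroxy-2-{3-[(2-methylbut-3-en-2-yl)oxy]-4-[(2-methylbut-3-yn-2-yl)oxy]phenyl}-3,4-dihydro-2H-chromen-3-yl radical | [CH]1Cc2ccc(O)cc2O[C@@H]1c1ccc(OC(C)(C)C#C)c(OC(C)(C)C=C)c1 | intermediate
19 | (2S)-2-{3-[(2-methylbut-3-en-2-yl)oxy]-4-[(2-methylbut-3-yn-2-yl)oxy]phenyl}-3,4-dihydro-2H-chromen-7-ol | C=CC(C)(C)Oc1cc([C@@H]2CCc3ccc(O)cc3O2)ccc1OC(C)(C)C#C | intermediate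
20 | kazinol B, (2S)-2-[8-hydroxy-2,2-dimethyl-7-(3-methylbut-2-en-1-yl)-2H-chromen-6-yl]-3,4-dihydro-2H-chromen-7-ol | CC(C)=CCc1c([C@@H]2CCc3ccc(O)cc3O2)cc2c(c1O)OC(C)(C)C=C2 | target

**Step count and risks**

Total steps: 12. Longest linear sequence: 9 (steps 1, 2, 3, 5, 6, 7, 10, 11, 12).

Three steps most likely to fail:

Step 10 (Ir allylic etherification). The ortho-iodo aryloxide is hindered and weakly nucleophilic, and the electron-rich branched ether can re-ionise on the catalyst, eroding branched/linear ratio and ee. The fallback sets out from 12 and uses an oxygen nucleophile that cannot leave again. Ir-catalysed allylic substitution of 12 with potassium triethylsilanolate and the mirror-image ligand gives triethyl{[(1R)-1-{3-[(2-methylbut-3-en-2-yl)oxy]-4-[(2-methylbut-3-yn-2-yl)oxy]phenyl}prop-2-en-1-yl]oxy}silane F1. TBAF frees (1R)-1-{3-[(2-methylbut-3-en-2-yl)oxy]-4-[(2-methylbut-3-yn-2-yl)oxy]phenyl}prop-2-en-1-ol F2. Mitsunobu etherification of F2 with 14 (PPh3, DIAD, toluene, −20 °C) inverts the centre and returns to the route at 15, which is desilylated to 16 as in step 10.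

Step 11 (new radical ring expansion). If hydrogen transfer outruns the 1,2-aryl shift, the product is the 3-methyl-2-aryl-dihydrobenzofuran; stannyl radicals may also add to the terminal alkyne. The fallback uses known chemistry, sets out from 16 and closes the ring by C–C coupling instead. 16 is first heated (o-xylene, 130 °C) so that both sigmatropic rearrangements run while the allyl ether is still open, giving 4-iodo-3-{[(1S)-1-[8-hydroxy-2,2-dimethyl-7-(3-methylbut-2-en-1-yl)-2H-chromen-6-yl]prop-2-en-1-yl]oxy}phenol F3. Its vinyl group is now the only terminal alkene, so 9-BBN (3.3 eq, THF, 0 °C → rt) gives selectively the B-alkyl-9-BBN adduct with both phenols as 9-BBN borinates F4. Intramolecular B-alkyl Suzuki–Miyaura coupling (Pd(dppf)Cl2, aq. K3PO4, DMF, 50 °C) then returns to the route at 20. The heating of 16 is the weak point of this fallback, since the acyclic aryl allyl ether could itself rearrange or ionise.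

Step 12 (double Claisen). Possible problems are incomplete chromene formation, benzofuran by-products, and partial loss of ee through a para-quinone methide while the 4'-oxygen is transiently a free phenol. The fallback sets out from 19 and replaces the thermal cascade by two catalysed steps near room temperature. Au(I)-catalysed 6-endo hydroarylation of the propargyl ether (Ph3PAuNTf2 2 mol %, CH2Cl2, rt) gives (2S)-2-{2,2-dimethyl-8-[(2-methylbut-3-en-2-yl)oxy]-2H-chromen-6-yl}-3,4-dihydro-2H-chromen-7-ol F5. Eu(fod)3-catalysed Claisen rearrangement (10 mol %, CHCl3, 50 °C) then returns to the route at 20.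

**Further compounds**

F1 | step 10 | triethyl{[(1R)-1-{3-[(2-methylbut-3-en-2-yl)oxy]-4-[(2-methylbut-3-yn-2-yl)oxy]phenyl}prop-2-en-1-yl]oxy}silane | C=C[C@@H](O[Si](CC)(CC)CC)c1ccc(OC(C)(C)C#C)c(OC(C)(C)C=C)c1
F2 | step 10 | (1R)-1-{3-[(2-methylbut-3-en-2-yl)oxy]-4-[(2-methylbut-3-yn-2-yl)oxy]phenyl}prop-2-en-1-ol | C=C[C@@H](O)c1ccc(OC(C)(C)C#C)c(OC(C)(C)C=C)c1
F3 | step 11 | 4-iodo-3-{[(1S)-1-[8-hydroxy-2,2-dimethyl-7-(3-methylbut-2-en-1-yl)-2H-chromen-6-yl]prop-2-en-1-yl]oxy}phenol | C=C[C@H](Oc1cc(O)ccc1I)c1cc2C=CC(C)(C)Oc2c(O)c1CC=C(C)C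
F4 | step 11 | B-alkyl-9-BBN adduct of F3 at the terminal carbon, both phenols as 9-BBN borinates | B1(C2CCCC1CCC2)CC[C@H](Oc1cc(OB2C3CCCC2CCC3)ccc1I)c1cc2C=CC(C)(C)Oc2c(OB2C3CCCC2CCC3)c1CC=C(C)C
F5 | step 12 | (2S)-2-{2,2-dimethyl-8-[(2-methylbut-3-en-2-yl)oxy]-2H-chromen-6-yl}-3,4-dihydro-2H-chromen-7-ol | C=CC(C)(C)Oc1cc([C@@H]2CCc3ccc(O)cc3O2)cc2C=CC(C)(C)Oc12
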